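The ten-membered ring is never cyclised; it is released by cutting a temporary transannular C3–C8 bond. In trans-decalinol 23 the cis unit C2–C1=C10(CH3)–C9 is held in cyclohexene ring B, and ring A carries O8–C8–C3–C4–O4 as a 1,3 push–pull array (axial O8–H, equatorial C4–O bond of a 4,15-spiro-epoxide). One titanium-promoted Grob fragmentation then gives the C8 ketone, the ring-trans C3=C4 alkene with free C15–OH and cyclodecadienone 24. Ring A with C4, C15 and C6 comes from (−)-quinic acid, ring B from metathesis; reduction at C8, epoxidation, lactonisation, methylenation, angeloylation and dihydroxylation follow.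

Key step: step 16

Remarks on the chemistry (one line each):
- Atoms carry the numbers of the target (C1–C15; each oxygen is named by its carbon; O12 is the oxygen on C12). β is the face on which C11 leaves C7, α the opposite face; all compounds are single enantiomers.
- Correction: the C3=C4 alkene made in step 16 has C2 and C5 trans on the ring, and because C15 outranks C5 its CIP descriptor is Z; 24 is therefore the (1(10)Z,3Z)-dienone.
- Design of the precursor: a methylide added to a C4 ketone would have to pass the axial O8 oxygen and would favour the epimer with axial C4–O, which cannot fragment. C4 is therefore taken from quinic acid with C15 already axial, and O8 is made later by addition to a C8 ketone anti to that axial carbon.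
- O6 (TBS) and O12 (pivalate) carry different groups so that they can be addressed separately after the fragmentation.

Step 1
Reactants: 1 (−)-quinic acid
Product: 2 quinide (1,5-lactone of 1; C15(=O)–O8 bridge; free 4α-OH, 6α-OH, 7α-OH)
Conditions: TsOH·H2O (cat.), toluene/DMF, reflux, Dean–Stark
Reagents that add atoms: none
Why: Acid-catalysed lactonisation joins the carboxyl group (C15) to the only hydroxyl that is cis to it (O8) after chair inversion, which locks ring A in the chair that has C15 axial and O4 equatorial on C4 and leaves all four stereocentres untouched.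

Step 2
Reactants: 2 quinide
Product: 3 6-O-TBS-quinide
Conditions: TBSCl (1.1 equiv), imidazole, DMF, 0 °C to rt
Reagents that add atoms: tert-butyldimethylsilyl chloride, CC(C)(C)[Si](C)(C)Cl
Why: Silyl ether formation is expected to pick the equatorial, unhindered O6 hydroxyl over the axial O7 hydroxyl next to the bridgehead and over the tertiary O4 hydroxyl, so that O7 alone remains for oxidation.

Step 3
Reactants: 3 6-O-TBS-quinide
Product: 4 6-O-TBS-7-oxoquinide (C7 ketone)
Conditions: Dess–Martin periodinane, CH2Cl2, rt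
Reagents that add atoms: none
Why: Dess–Martin oxidation converts the one remaining secondary alcohol into the C7 ketone under neutral conditions, and the tertiary C4 hydroxyl cannot be oxidised.

Step 4
Reactants: 4 C7 ketone; 5 methyl (triphenylphosphoranylidene)acetate
Product: 6 methyl (E)-(6-O-TBS-quinid-7-ylidene)acetate
Conditions: toluene, 90 °C
Reagents that add atoms: methyl (triphenylphosphoranylidene)acetate (5), COC(=O)C=P(c1ccccc1)(c1ccccc1)c1ccccc1
Why: Wittig olefination with a stabilised ylide works on this α,α'-dioxygenated and therefore electrophilic ketone without added base, so neither the lactone nor the α-silyloxy centre C6 is endangered, and the alkene geometry is of no consequence because C11 becomes a methylene group.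

Step 5
Reactants: 6 enoate
Product: 7 methyl (6-O-TBS-quinid-7β-yl)acetate (H7 α; C11 equatorial and trans to O6)
Conditions: H2 (1 atm), 5% Rh/Al2O3, EtOAc, rt
Reagents that add atoms: none
Why: Heterogeneous hydrogenation should deliver hydrogen to C7 from the convex α-face, because the axial C8–O bond of the lactone bridge shields the β-face, which places the acetate chain equatorial and trans to O6, and rhodium is chosen to avoid hydrogenolysis of the allylic C–O bonds.

Step 6
Reactants: 7 lactone ester
Product: 8 ring-A tetraol (4α-OH, 4β-CH2OH, 6α-OTBS, 7β-CH2CH2OH, 8β-OH)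
Conditions: LiAlH4, THF, 0 °C to rt; aq. Rochelle salt
Reagents that add atoms: none
Why: Hydride reduction with LiAlH4 turns the bridging lactone into the C15 carbinol plus the free O8 hydroxyl and the methyl ester into the C12 carbinol, without touching a stereocentre or the silyl ether.

Step 7
Reactants: 8 tetraol
Product: 9 4,15-O-isopropylidene diol (free 8β-OH and C12–OH)
Conditions: 2,2-dimethoxypropane, PPTS (cat.), acetone, rt
Reagents that add atoms: 2,2-dimethoxypropane, COC(C)(C)OC
Why: Acetonide formation by acid-catalysed transketalisation selects the only 1,2-diol, O4–H with C15–OH, as a five-membered dioxolane, which masks the future epoxide oxygens while C8 is taken to the ketone.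

Step 8
Reactants: 9 acetonide diol
Product: 10 12-O-pivalate (free 8β-OH)
Conditions: PivCl (1.1 equiv), pyridine, CH2Cl2, −20 to 0 °C
Reagents that add atoms: pivaloyl chloride, CC(C)(C)C(=O)Cl
Why: Acylation is selective for the primary C12 hydroxyl over the axial secondary O8 hydroxyl, which is shielded by the syn-axial C15, and it gives O12 a group that differs from the silyl ether on O6.

Step 9
Reactants: 10 pivalate alcohol
Product: 11 C8 ketone
Conditions: Dess–Martin periodinane, CH2Cl2, rt
Reagents that add atoms: none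
Why: Dess–Martin oxidation of the remaining secondary alcohol gives the C8 ketone under non-basic conditions, so the β-oxygen substituents at C4 and C6 are not eliminated.

Step 10
Reactants: 11 C8 ketone; 12 N,N-dimethylmethyleneiminium iodide
Product: 15 3-methylene C8 ketone, via Mannich base 13 (not isolated), via methiodide 14 (not isolated)
Conditions: LiN(iPr)2, THF, −78 °C; 12, −78 °C to rt; then CH3I, CH2Cl2, rt; then aq. NaHCO3
Reagents that add atoms: N,N-dimethylmethyleneiminium iodide (12), C[N+](C)=C.[I-]
Why: Eschenmoser methylenation, a Mannich reaction of the kinetic lithium enolate formed at the C3 methylene and not at the C7 methine, followed by quaternisation and elimination of trimethylamine, puts the future C2 on C3, and the equatorial C4–O and C6–O bonds lie near the nodal plane of the enolate so that E1cB loss of alkoxide is slow.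

Step 11
Reactants: 15 3-methylene ketone; 16 vinylmagnesium bromide
Product: 17 3β-allyl C8 ketone (H3 α; allyl equatorial)
Conditions: CuBr·SMe2 (0.2 equiv), THF, −78 °C; then sat. aq. NH4Cl at −78 °C
Reagents that add atoms: vinylmagnesium bromide (16), C=C[Mg]Br
Why: Copper-catalysed conjugate addition of the vinyl Grignard reagent to the exocyclic enone gives the C3=C8 enolate regiospecifically, and its protonation on carbon should occur axially from the α-face, anti to the axial C15 on C4, which sets H3 α and the allyl group equatorial, the arrangement that is also the more stable one.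

Step 12
Reactants: 17 acetonide ketone
Product: 18 3β-allyl keto diol (4α-OH, C15–OH)
Conditions: AcOH/THF/H2O (3:1:1), rt
Reagents that add atoms: none
Why: Mild aqueous acid hydrolyses the terminal dioxolane to the 4,15-diol, while the secondary TBS ether and the pivalate are expected to survive.

Step 13
Reactants: 18 keto diol
Product: 20 3β-allyl 4,15-epoxy ketone (O4 α and equatorial; C15 β and axial), via monotosylate 19 (not isolated)
Conditions: TsCl, pyridine, DMAP (cat.), CH2Cl2, 0 °C; then NaH (1.1 equiv), THF, 0 °C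
Reagents that add atoms: none
Why: Selective sulfonylation of the primary C15 hydroxyl followed by intramolecular Williamson closure (3-exo-tet) by the O4 alkoxide gives the spiro-epoxide with retention at C4 because only the C15–O bond is replaced, and it is done while C8 is still a ketone so that no O8 hydroxyl can compete for C15.

Step 14
Reactants: 20 epoxy ketone; 21 2-methylallylmagnesium chloride
Product: 22 3β-allyl-8α-(2-methylallyl)-8β-ol (O8 axial)
Conditions: CeCl3, THF, −78 °C; sat. aq. NH4Cl
Reagents that add atoms: 2-methylallylmagnesium chloride (21), CC(=C)C[Mg]Cl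
Why: Organocerium 1,2-addition is non-basic and spares the epoxide and the pivalate, and because the axial C15 on C4 blocks axial attack on the C8 carbonyl the reagent enters equatorially, which sets the new stereocentre with O8 axial (β, cis to the C7 chain and syn to C15) and C9 equatorial.

Step 15
Reactants: 22 diene carbinol
Product: 23 trans-decalinol (8β-OH, H3 α, 4,15-spiro-epoxide, 6α-OTBS, 7β-CH2CH2OPiv, ring B C1=C10 with C14 on C10)
Conditions: second-generation Grubbs catalyst RuCl2(=CHPh)(PCy3)(H2IMes) (5 mol%), CH2Cl2, 40 °C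
Reagents that add atoms: none
Why: Ring-closing metathesis of the equatorial allyl (on C3) and 2-methylallyl (on C8) groups closes cyclohexene ring B as a trans-fused decalin with loss of ethene and fixes the C1=C10 alkene cis with the methyl group on C10.

Step 16
Reactants: 23 trans-decalinol
Product: 24 (1(10)Z,3Z)-cyclodecadien-8-one (ring-trans C3=C4 bearing C15H2OH, 6α-OTBS, 7β-CH2CH2OPiv)
Conditions: Ti(OiPr)4 (2 equiv), CH2Cl2, 0 °C to reflux; aq. Rochelle salt
Reagents that add atoms: none
Why: Titanium tetraisopropoxide exchanges onto the axial O8 hydroxyl while a second titanium centre coordinates the epoxide oxygen; the O8 lone pair then pushes into C8, the C3–C8 σ bond shared by rings A and B breaks, and the C4–O bond of the spiro-epoxide, which is equatorial on ring A and therefore antiperiplanar to C3–C8, leaves in a concerted Grob fragmentation. The closest known reaction type is the titanium-alkoxide-promoted epoxy-alcohol fragmentation of bicyclic tertiary carbinols to medium-ring hydroxy ketones, itself a variant of the Grob/Wharton fragmentation of decalin 1,3-diol monosulfonates. The ten-membered ring is not closed end to end but released by scission of the fusion bond of two six-membered rings, so no closure mode applies and epoxide strain pays for the medium-ring strain. No stereocentre is formed: C6 and C7 pass through untouched, C2 (equatorial on C3 of the trans-decalin) ends trans to C5 across C3=C4, and C1=C10 stays cis as in the cyclohexene. The step needs fragmentation to beat attack of O8 on C15 (a disfavoured 5-endo epoxide opening) and ionisation without C–C cleavage; the rigid trans-fusion that locks the antiperiplanar array and the tertiary, Lewis-acid-activated C4–O bond secure this.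

Step 17
Reactants: 24 silyloxy dienone
Product: 25 6α-hydroxy dienone
Conditions: HF·pyridine, pyridine, THF, 0 °C to rt
Reagents that add atoms: none
Why: Fluoride-mediated desilylation under buffered conditions frees the O6 hydroxyl without base, so the β-hydroxy ketone is exposed neither to retro-aldol cleavage nor to conjugation of the β,γ-alkene, and the pivalate is unaffected.

Step 18
Reactants: 25 β-hydroxy ketone
Product: 26 6-O-acetyl-8β-ol
Conditions: SmI2 (0.3 equiv), CH3CHO (8 equiv), THF, −10 °C
Reagents that add atoms: acetaldehyde, CC=O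
Why: Evans–Tishchenko reduction: the samarium-bound hemiacetal formed from O6 and acetaldehyde delivers its hydride to C8 through a six-membered chair on the face syn to O6, which sets the 8β-alcohol (1,3-anti to O6) and leaves O6 as an acetate, so the two oxygens are differentiated.

Step 19
Reactants: 26 diol monoacetate
Product: 27 15-O-TBDPS ether (free 8β-OH)
Conditions: TBDPSCl (1.05 equiv), imidazole, CH2Cl2, 0 °C
Reagents that add atoms: tert-butyldiphenylsilyl chloride, CC(C)(C)[Si](Cl)(c1ccccc1)c1ccccc1
Why: Silylation with the bulky chlorosilane is selective for the primary allylic C15 hydroxyl over the secondary O8 hydroxyl, which must stay free to direct the next step.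

Step 20
Reactants: 27 homoallylic alcohol
Product: 28 1β,10β-epoxide (C14 α; free 8β-OH)
Conditions: VO(acac)2 (5 mol%), tBuOOH, CH2Cl2, 0 °C to rt
Reagents that add atoms: tert-butyl hydroperoxide, CC(C)(C)OO
Why: Vanadium-catalysed hydroxyl-directed epoxidation delivers oxygen from the O8-bound peroxo complex to the homoallylic (Z)-C1=C10 alkene on the face syn to O8 (1,3-syn), giving the β-epoxide, whereas the C3=C4 alkene has no free directing hydroxyl and is left alone.

Step 21
Reactants: 28 epoxy alcohol
Product: 29 8-O-TES ether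
Conditions: TESCl, imidazole, DMAP (cat.), CH2Cl2, 0 °C to rt
Reagents that add atoms: triethylsilyl chloride, CC[Si](Cl)(CC)CC
Why: Silyl ether formation protects O8 with a group that can later be removed in the presence of the primary TBDPS ether.

Step 22
Reactants: 29 acetate pivalate
Product: 30 6α,12-diol
Conditions: iBu2AlH (5 equiv), CH2Cl2, −78 °C; aq. Rochelle salt
Reagents that add atoms: none
Why: Reduction with diisobutylaluminium hydride at low temperature cleaves both the O6 acetate and the O12 pivalate to the alcohols, at a temperature where the trisubstituted epoxide and the silyl ethers should be inert.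

Step 23
Reactants: 30 1,4-diol
Product: 32 trans-fused 6,12-lactone, via lactol 31 (not isolated)
Conditions: TEMPO (0.2 equiv), PhI(OAc)2 (3 equiv), CH2Cl2, rt
Reagents that add atoms: none
Why: TEMPO-catalysed oxidation is selective for the primary C12 alcohol, whose aldehyde is trapped by O6, the only free hydroxyl, as the lactol and oxidised on to the γ-lactone (oxidative lactonisation of a 1,4-diol).

Step 24
Reactants: 32 lactone; 12 N,N-dimethylmethyleneiminium iodide
Product: 35 α-methylene lactone, via Mannich base 33 (not isolated), via methiodide 34 (not isolated)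
Conditions: LiN(iPr)2, THF, −78 °C; 12, −78 °C to rt; then CH3I, CH2Cl2, rt; then aq. NaHCO3
Reagents that add atoms: N,N-dimethylmethyleneiminium iodide (12), C[N+](C)=C.[I-]
Why: Eschenmoser methylenation of the lactone enolate (Mannich reaction, quaternisation, elimination) installs C13 as the exocyclic methylene group on C11 at a stage where no angelate is yet present to be deprotonated.

Step 25
Reactants: 35 silyl-protected methylene lactone
Product: 36 8β-ol
Conditions: HF·pyridine, pyridine, THF, 0 °C
Reagents that add atoms: none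
Why: Buffered HF·pyridine removes the secondary triethylsilyl ether much faster than the primary TBDPS ether and leaves the epoxide and the α-methylene lactone intact.

Step 26
Reactants: 36 8β-ol; 37 angelic acid
Product: 38 8-O-angelate
Conditions: 37, 2,4,6-trichlorobenzoyl chloride, Et3N, toluene, rt; then 36, DMAP, 60 °C
Reagents that add atoms: angelic acid (37), C/C=C(/C)C(=O)O
Why: Yamaguchi esterification through the mixed 2,4,6-trichlorobenzoic anhydride acylates the hindered O8 hydroxyl, the only free secondary alcohol, and is the method of choice for angelates because it avoids isomerisation to the tiglate.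

Step 27
Reactants: 38 silyl ether
Product: 39 15-ol (allylic alcohol)
Conditions: Bu4NF/AcOH (1:1), THF, 0 °C to rt
Reagents that add atoms: none
Why: Fluoride buffered with acetic acid cleaves the TBDPS ether without exposing the α-methylene lactone, the angelate or the epoxide to base.

Step 28
Reactants: 39 allylic alcohol
Product: 40 target (3β-OH, 4α-OH, C15 β)
Conditions: OsO4 (1.1 equiv), (DHQ)2PHAL (1.2 equiv), CH2Cl2, −78 °C; then aq. NaHSO3
Reagents that add atoms: osmium tetroxide, O=[Os](=O)(=O)=O
Why: Sharpless-type asymmetric dihydroxylation adds both hydroxyls suprafacially to the ring-trans C3=C4 alkene, the only electron-rich alkene left, and with the vinylic hydrogen of C3 in the hindered quadrant the dihydroquinine ligand directs osmium to the face that gives (3S,4R), that is 3β-OH and 4α-OH with C15 β.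

Compound list
1 | (−)-quinic acid, (1S,3R,4S,5R)-1,3,4,5-tetrahydroxycyclohexane-1-carboxylic acid | O[C@@H]1C[C@@](O)(C(=O)O)C[C@@H](O)[C@@H]1O | starting material
2 | quinide (1,5-lactone of 1; C15(=O)–O8 bridge; free 4α-OH, 6α-OH, 7α-OH) | O[C@@H]1C[C@]2(O)C[C@@H](OC2=O)[C@@H]1O | intermediate
3 | 6-O-TBS-quinide | CC(C)(C)[Si](C)(C)O[C@@H]1C[C@]2(O)C[C@@H](OC2=O)[C@@H]1O | intermediate
4 | 6-O-TBS-7-oxoquinide | CC(C)(C)[Si](C)(C)O[C@@H]1C[C@]2(O)C[C@@H](OC2=O)C1=O | intermediate
5 | methyl (triphenylphosphoranylidene)acetate | COC(=O)C=P(c1ccccc1)(c1ccccc1)c1ccccc1 | starting material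
6 | methyl (E)-(6-O-TBS-quinid-7-ylidene)acetate | CC(C)(C)[Si](C)(C)O[C@@H]1C[C@]2(O)C[C@@H](OC2=O)/C1=C\C(=O)OC | intermediate
7 | methyl (6-O-TBS-quinid-7β-yl)acetate (H7 α) | CC(C)(C)[Si](C)(C)O[C@@H]1C[C@]2(O)C[C@@H](OC2=O)[C@H]1CC(=O)OC | intermediate
8 | ring-A tetraol (4α-OH, 4β-CH2OH, 6α-OTBS, 7β-CH2CH2OH, 8β-OH) | CC(C)(C)[Si](C)(C)O[C@@H]1C[C@@](O)(CO)C[C@@H](O)[C@H]1CCO | intermediate
9 | 4,15-O-isopropylidene derivative of 8 | CC(C)(C)[Si](C)(C)O[C@@H]1C[C@]2(OC(C)(C)OC2)C[C@@H](O)[C@H]1CCO | intermediate
10 | 12-O-pivalate of 9 | CC(C)(C)[Si](C)(C)O[C@@H]1C[C@]2(OC(C)(C)OC2)C[C@@H](O)[C@H]1CCOC(=O)C(C)(C)C | intermediate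
11 | C8 ketone of 10 | CC(C)(C)[Si](C)(C)O[C@@H]1C[C@]2(OC(C)(C)OC2)CC(=O)[C@H]1CCOC(=O)C(C)(C)C | intermediate
12 | N,N-dimethylmethyleneiminium iodide (Eschenmoser's salt) | C[N+](C)=C.[I-] | starting material
13 | 3-(dimethylaminomethyl) C8 ketone (Mannich base; C3 unassigned) | CC(C)(C)[Si](C)(C)O[C@@H]1C[C@]2(OC(C)(C)OC2)C(CN(C)C)C(=O)[C@H]1CCOC(=O)C(C)(C)C | intermediate
14 | methiodide of 13 | CC(C)(C)[Si](C)(C)O[C@@H]1C[C@]2(OC(C)(C)OC2)C(C[N+](C)(C)C)C(=O)[C@H]1CCOC(=O)C(C)(C)C.[I-] | intermediate
15 | 3-methylene C8 ketone | CC(C)(C)[Si](C)(C)O[C@@H]1C[C@]2(OC(C)(C)OC2)C(=C)C(=O)[C@H]1CCOC(=O)C(C)(C)C | intermediate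
16 | vinylmagnesium bromide | C=C[Mg]Br | starting material
17 | 3β-allyl C8 ketone (H3 α) | CC(C)(C)[Si](C)(C)O[C@@H]1C[C@]2(OC(C)(C)OC2)[C@@H](CC=C)C(=O)[C@H]1CCOC(=O)C(C)(C)C | intermediate
18 | 3β-allyl keto diol (4α-OH, C15–OH) | CC(C)(C)[Si](C)(C)O[C@@H]1C[C@@](O)(CO)[C@@H](CC=C)C(=O)[C@H]1CCOC(=O)C(C)(C)C | intermediate
19 | 15-O-tosylate of 18 | CC(C)(C)[Si](C)(C)O[C@@H]1C[C@@](O)(COS(=O)(=O)c2ccc(C)cc2)[C@@H](CC=C)C(=O)[C@H]1CCOC(=O)C(C)(C)C | intermediate
20 | 3β-allyl 4,15-epoxy C8 ketone (O4 α) | CC(C)(C)[Si](C)(C)O[C@@H]1C[C@@]2(CO2)[C@@H](CC=C)C(=O)[C@H]1CCOC(=O)C(C)(C)C | intermediate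
21 | 2-methylallylmagnesium chloride | CC(=C)C[Mg]Cl | starting material
22 | 3β-allyl-8α-(2-methylallyl)-8β-ol | CC(C)(C)[Si](C)(C)O[C@@H]1C[C@@]2(CO2)[C@@H](CC=C)[C@](O)(CC(C)=C)[C@H]1CCOC(=O)C(C)(C)C | intermediate
23 | trans-decalinol precursor (8β-OH, H3 α, 4,15-spiro-epoxide, 6α-OTBS, 7β-CH2CH2OPiv) | CC(C)(C)[Si](C)(C)O[C@@H]1C[C@@]2(CO2)[C@H]3CC=C(C)C[C@]3(O)[C@H]1CCOC(=O)C(C)(C)C | intermediate
24 | (1(10)Z,3Z)-15-hydroxy-6α-(TBS-oxy)-7β-(2-pivaloyloxyethyl)cyclodeca-1(10),3-dien-8-one | CC(C)(C)[Si](C)(C)O[C@@H]1C/C(CO)=C/C/C=C(C)\CC(=O)[C@H]1CCOC(=O)C(C)(C)C | intermediate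
25 | 6α,15-dihydroxy dienone | O[C@@H]1C/C(CO)=C/C/C=C(C)\CC(=O)[C@H]1CCOC(=O)C(C)(C)C | intermediate
26 | 6-O-acetyl-8β,15-diol | CC(=O)O[C@@H]1C/C(CO)=C/C/C=C(C)\C[C@@H](O)[C@H]1CCOC(=O)C(C)(C)C | intermediate
27 | 15-O-TBDPS ether of 26 | CC(=O)O[C@@H]1C/C(CO[Si](c2ccccc2)(c2ccccc2)C(C)(C)C)=C/C/C=C(C)\C[C@@H](O)[C@H]1CCOC(=O)C(C)(C)C | intermediate
28 | 1β,10β-epoxide of 27 | CC(=O)O[C@@H]1C/C(CO[Si](c2ccccc2)(c2ccccc2)C(C)(C)C)=C/C[C@H]2O[C@@]2(C)C[C@@H](O)[C@H]1CCOC(=O)C(C)(C)C | intermediate
29 | 8-O-TES ether of 28 | CC(=O)O[C@@H]1C/C(CO[Si](c2ccccc2)(c2ccccc2)C(C)(C)C)=C/C[C@H]2O[C@@]2(C)C[C@@H](O[Si](CC)(CC)CC)[C@H]1CCOC(=O)C(C)(C)C | intermediate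
30 | 6α,12-diol | O[C@@H]1C/C(CO[Si](c2ccccc2)(c2ccccc2)C(C)(C)C)=C/C[C@H]2O[C@@]2(C)C[C@@H](O[Si](CC)(CC)CC)[C@H]1CCO | intermediate
31 | 6,12-lactol (C12 unassigned) | OC1O[C@@H]2C/C(CO[Si](c3ccccc3)(c3ccccc3)C(C)(C)C)=C/C[C@H]3O[C@@]3(C)C[C@@H](O[Si](CC)(CC)CC)[C@H]2C1 | intermediate
32 | trans-fused 6,12-lactone | O=C1O[C@@H]2C/C(CO[Si](c3ccccc3)(c3ccccc3)C(C)(C)C)=C/C[C@H]3O[C@@]3(C)C[C@@H](O[Si](CC)(CC)CC)[C@H]2C1 | intermediate
33 | 11-(dimethylaminomethyl) lactone (Mannich base; C11 unassigned) | CN(C)CC1C(=O)O[C@@H]2C/C(CO[Si](c3ccccc3)(c3ccccc3)C(C)(C)C)=C/C[C@H]3O[C@@]3(C)C[C@@H](O[Si](CC)(CC)CC)[C@@H]12 | intermediate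
34 | methiodide of 33 | C[N+](C)(C)CC1C(=O)O[C@@H]2C/C(CO[Si](c3ccccc3)(c3ccccc3)C(C)(C)C)=C/C[C@H]3O[C@@]3(C)C[C@@H](O[Si](CC)(CC)CC)[C@@H]12.[I-] | intermediate
35 | α-methylene lactone (8-O-TES, 15-O-TBDPS) | C=C1C(=O)O[C@@H]2C/C(CO[Si](c3ccccc3)(c3ccccc3)C(C)(C)C)=C/C[C@H]3O[C@@]3(C)C[C@@H](O[Si](CC)(CC)CC)[C@@H]12 | intermediate
36 | α-methylene lactone 8β-ol | C=C1C(=O)O[C@@H]2C/C(CO[Si](c3ccccc3)(c3ccccc3)C(C)(C)C)=C/C[C@H]3O[C@@]3(C)C[C@@H](O)[C@@H]12 | intermediate
37 | angelic acid, (Z)-2-methylbut-2-enoic acid | C/C=C(/C)C(=O)O | starting material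
38 | 8-O-angelate (15-O-TBDPS) | C=C1C(=O)O[C@@H]2C/C(CO[Si](c3ccccc3)(c3ccccc3)C(C)(C)C)=C/C[C@H]3O[C@@]3(C)C[C@@H](OC(=O)/C(C)=C\C)[C@@H]12 | intermediate
39 | 8-O-angelate 15-ol (ring-trans C3=C4) | C=C1C(=O)O[C@@H]2C/C(CO)=C/C[C@H]3O[C@@]3(C)C[C@@H](OC(=O)/C(C)=C\C)[C@@H]12 | intermediate
40 | CNP0307250.1 (8β-angeloyloxy-1β,10β-epoxy-3β,4α,15-trihydroxy-germacr-11(13)-en-6α,12-olide) | C=C1C(=O)O[C@@H]2C[C@@](O)(CO)[C@@H](O)C[C@H]3O[C@@]3(C)C[C@@H](OC(=O)/C(C)=C\C)[C@@H]12 | target

Total step count: 28. Longest linear sequence: 28 steps (1 to 40).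

Steps most likely to fail

Step 16. The epoxide may ionise without C–C cleavage, the O8 alkoxide may capture C15, or the product may recyclise across the ring under the Lewis acid. The fallback changes the mechanism from heterolytic to radical. Setting out from 23, the O8 alkoxyl radical is generated by the hypoiodite method (PhI(OAc)2, I2, visible light, CH2Cl2). β-Scission of C8–C3 gives the C8 ketone and a C3 radical, which opens the neighbouring oxirane; the resulting C15 alkoxyl species is reduced to the alcohol on thiosulfate work-up. This returns to the route at 24 without a new isolated compound (F0). The C3=C4 geometry would then rest on the conformation of the ring-opened radical and no longer on the ring fusion.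

Step 20. The directed epoxidation may show poor facial selectivity on the flexible ten-membered ring. The fallback sets the epoxide on the rigid bicycle instead. Setting out from 23, VO(acac)2/tBuOOH epoxidises the ring-B alkene cis to the axial O8 hydroxyl, which sits directly over the β-face of the homoallylic C1=C10 bond, to give the bis-epoxide F1. Fragmentation as in step 16 gives the epoxy ketone F2, desilylation as in step 17 the hydroxy ketone F3, and Evans–Tishchenko reduction as in step 18 the acetate F4. Silylation as in step 19 returns to the route at 28. The price is that the fragmentation must then tolerate the second oxirane, whose C10–O bond is not antiperiplanar to C8–C9.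

Step 28. Osmylation may occur on the wrong alkene face if the conformational bias of the ring overrides the ligand. The fallback replaces reagent control by a directing group at an earlier stage. Setting out from 30, whose free O6 hydroxyl is homoallylic to C4, hydrogen-bond-directed osmylation with OsO4·TMEDA (CH2Cl2, −78 °C, reductive work-up) should place O4 syn to O6 (α) and hence O3 β, giving tetraol F5. Oxidative lactonisation as in step 23 gives F6, silylation of the secondary O3 hydroxyl (TBSCl, imidazole) F7, methylenation as in step 24 F8, removal of the triethylsilyl group as in step 25 F9, and Yamaguchi angeloylation as in step 26 F10. Global desilylation with buffered fluoride returns to the route at 40.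

Further compounds
F0 | step 16 | none | none
F1 | step 20 | 1β,10β-epoxide of decalinol 23 (bis-epoxide) | CC(C)(C)[Si](C)(C)O[C@@H]1C[C@@]2(CO2)[C@H]3C[C@H]4O[C@@]4(C)C[C@]3(O)[C@H]1CCOC(=O)C(C)(C)C
F2 | step 20 | 1β,10β-epoxy-15-hydroxy-6α-(TBS-oxy) cyclodec-3-en-8-one | CC(C)(C)[Si](C)(C)O[C@@H]1C/C(CO)=C/C[C@H]2O[C@@]2(C)CC(=O)[C@H]1CCOC(=O)C(C)(C)C
F3 | step 20 | 1β,10β-epoxy-6α,15-dihydroxy cyclodec-3-en-8-one | O[C@@H]1C/C(CO)=C/C[C@H]2O[C@@]2(C)CC(=O)[C@H]1CCOC(=O)C(C)(C)C
F4 | step 20 | 6-O-acetyl-1β,10β-epoxy-8β,15-diol | CC(=O)O[C@@H]1C/C(CO)=C/C[C@H]2O[C@@]2(C)C[C@@H](O)[C@H]1CCOC(=O)C(C)(C)C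
F5 | step 28 | 3β,4α,6α,12-tetraol (8-O-TES, 15-O-TBDPS, 1β,10β-epoxide) | O[C@@H]1C[C@@](O)(CO[Si](c2ccccc2)(c2ccccc2)C(C)(C)C)[C@@H](O)C[C@H]2O[C@@]2(C)C[C@@H](O[Si](CC)(CC)CC)[C@H]1CCO
F6 | step 28 | 3β,4α-dihydroxy 6,12-lactone | O=C1O[C@@H]2C[C@@](O)(CO[Si](c3ccccc3)(c3ccccc3)C(C)(C)C)[C@@H](O)C[C@H]3O[C@@]3(C)C[C@@H](O[Si](CC)(CC)CC)[C@H]2C1
F7 | step 28 | 3-O-TBS ether of F6 | O=C1O[C@@H]2C[C@@](O)(CO[Si](c3ccccc3)(c3ccccc3)C(C)(C)C)[C@@H](O[Si](C)(C)C(C)(C)C)C[C@H]3O[C@@]3(C)C[C@@H](O[Si](CC)(CC)CC)[C@H]2C1
F8 | step 28 | α-methylene lactone of F7 | C=C1C(=O)O[C@@H]2C[C@@](O)(CO[Si](c3ccccc3)(c3ccccc3)C(C)(C)C)[C@@H](O[Si](C)(C)C(C)(C)C)C[C@H]3O[C@@]3(C)C[C@@H](O[Si](CC)(CC)CC)[C@@H]12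
F9 | step 28 | 8β-ol of F8 | C=C1C(=O)O[C@@H]2C[C@@](O)(CO[Si](c3ccccc3)(c3ccccc3)C(C)(C)C)[C@@H](O[Si](C)(C)C(C)(C)C)C[C@H]3O[C@@]3(C)C[C@@H](O)[C@@H]12
F10 | step 28 | 8-O-angelate of F9 (3-O-TBS, 15-O-TBDPS target) | C=C1C(=O)O[C@@H]2C[C@@](O)(CO[Si](c3ccccc3)(c3ccccc3)C(C)(C)C)[C@@H](O[Si](C)(C)C(C)(C)C)C[C@H]3O[C@@]3(C)C[C@@H](OC(=O)/C(C)=C\C)[C@@H]12
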